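The side chain is added last, so everything rests on the cyclopenta[c]pyridine core. Its carbinol carbon C6 lies between C5H2 and methyl-bearing C7 in the cyclopentane ring. It is therefore read as carbon monoxide placed between a terminal alkyne carbon (C5) and the far end of an (E)-crotyl alkene (C7). One intramolecular Pauson–Khand (2+2+1) reaction of an acyclic carbamate-linked aza-1,7-enyne forms C4a–C7a, C6–C7 and finally C5–C6, closing the piperidine and cyclopentenone rings together. The alkene geometry becomes the trans C7-methyl/C7a–C1 relation, and the purchased C4 stereocentre steers C7a. Two directed reductions then set C6 and C4a.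

Key step: step 5

Remark on numbering: ring locants are those of cyclopenta[c]pyridine (C1, N2, C3, C4, C4a, C5, C6, C7, C7a). Primed locants belong to the acyl chain.
Assumption: amine 2 is used as its free base of E configuration.

Step 1
Reactants: 1 (R)-3-bromo-2-methylpropan-1-ol; 2 (E)-but-2-en-1-amine
Product: 3 (2S)-3-[(2E)-but-2-en-1-ylamino]-2-methylpropan-1-ol
Conditions: 2 (4 equiv), K2CO3 (1.2 equiv), MeCN, 70 °C, sealed flask
Reagents that add atoms: none
Why: SN2 amination at the primary carbon leaves the adjacent stereocentre untouched (the descriptor changes from R to S only through the ranking of the substituents), and the excess of volatile amine suppresses double alkylation.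

Step 2
Reactants: 3 (2S)-3-[(2E)-but-2-en-1-ylamino]-2-methylpropan-1-ol
Product: 4 methyl N-[(2E)-but-2-en-1-yl]-N-[(2S)-3-hydroxy-2-methylpropyl]carbamate
Conditions: ClCO2Me (1.05 equiv), NaHCO3, CH2Cl2/H2O, 0 °C
Reagents that add atoms: methyl chloroformate, COC(=O)Cl
Why: Schotten–Baumann acylation is selective for the secondary amine over the primary alcohol, and the methyl carbamate removes the basicity that would disturb cobalt and iridium while serving as the latent N-methyl group.

Step 3
Reactants: 4 methyl N-[(2E)-but-2-en-1-yl]-N-[(2S)-3-hydroxy-2-methylpropyl]carbamate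
Product: 5 methyl N-[(2E)-but-2-en-1-yl]-N-[(2S)-2-methyl-3-oxopropyl]carbamate
Conditions: Dess–Martin periodinane (1.2 equiv), CH2Cl2, 0 °C to rt; used without storage
Reagents that add atoms: none
Why: Dess–Martin oxidation runs under near-neutral conditions, so the alpha-stereocentre of the aldehyde should not epimerise and the alkene and carbamate are untouched.

Step 4
Reactants: 5 methyl N-[(2E)-but-2-en-1-yl]-N-[(2S)-2-methyl-3-oxopropyl]carbamate
Product: 6 methyl N-[(2E)-but-2-en-1-yl]-N-[(2R)-2-methylbut-3-yn-1-yl]carbamate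
Conditions: dimethyl (1-diazo-2-oxopropyl)phosphonate (1.3 equiv), K2CO3 (2 equiv), MeOH, 0 °C to rt
Reagents that add atoms: dimethyl (1-diazo-2-oxopropyl)phosphonate (Ohira–Bestmann reagent), COP(=O)(OC)C(=[N+]=[N-])C(C)=O
Why: Seyferth–Gilbert homologation with the Ohira–Bestmann reagent turns the aldehyde into the terminal alkyne under mild carbonate conditions that preserve alpha-methyl stereocentres (descriptor S to R by ranking only), and methanol cannot scramble a methyl carbamate.

Step 5
Reactants: 6 methyl N-[(2E)-but-2-en-1-yl]-N-[(2R)-2-methylbut-3-yn-1-yl]carbamate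
Product: 8 methyl (4R,7S,7aS)-4,7-dimethyl-6-oxo-1,3,4,6,7,7a-hexahydro-2H-cyclopenta[c]pyridine-2-carboxylate, via dicobalt hexacarbonyl alkyne complex 7 (not isolated)
Conditions: Co2(CO)8 (1.1 equiv), 1,2-dichloroethane (0.05 M), rt, 2 h; then n-BuSMe (3.5 equiv), 83 °C; filtration through Celite
Reagents that add atoms: dicobalt octacarbonyl, Co2(CO)8, source of the C6 carbonyl, [C-]#[O+].[C-]#[O+].[C-]#[O+].[C-]#[O+].[C-]#[O+].[C-]#[O+].[C-]#[O+].[C-]#[O+].[Co].[Co]
Why: Co2(CO)8 binds the terminal alkyne as complex 7, sulfide-assisted loss of one CO lets the crotyl alkene coordinate and insert into the bond between cobalt and the internal alkyne carbon (C4a–C7a), CO migrates onto cobalt-bound C7 (C6–C7), and reductive elimination joins acyl carbon C6 to the former alkyne terminus C5. The closest known reaction type is the cobalt-mediated intramolecular Pauson–Khand reaction of N-acyl aza-1,7-enynes, a (2+2+1) cycloaddition. The piperidine ring closes in the insertion event, 6-exo with respect to both the alkyne and the alkene, and the cyclopentenone ring closes in the last event, when the six-membered acylcobaltacycle contracts as C5–C6 forms. C7 and C7a arise from suprafacial addition to the (E)-alkene, so the C7 methyl and the C7a–C1 bond must end trans, while C7a is set relative to C4 by a chair-like tether with the C4 methyl equatorial, which places H4 and H7a on the same face. Regiochemistry is fixed by the tether, so the step needs only this 1,3-diastereoselection, and the unsubstituted alkyne terminus secures it because an equatorial C4 methyl then meets only H5 in allylic 1,3-strain. The planar carbamate nitrogen brings the reacting ends together and keeps the nitrogen lone pair away from cobalt.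

Step 6
Reactants: 8 methyl (4R,7S,7aS)-4,7-dimethyl-6-oxo-1,3,4,6,7,7a-hexahydro-2H-cyclopenta[c]pyridine-2-carboxylate
Product: 9 methyl (4R,6S,7S,7aS)-6-hydroxy-4,7-dimethyl-1,3,4,6,7,7a-hexahydro-2H-cyclopenta[c]pyridine-2-carboxylate (hydroxyl cis to the C7 methyl and to H7a)
Conditions: LiBH(s-Bu)3 (1.2 equiv), THF, −78 °C; then aq NaOH, H2O2, 0 °C
Reagents that add atoms: none
Why: Steric-approach-controlled 1,2-reduction, in which the fully substituted beta-carbon C4a blocks conjugate hydride delivery and the bulky borohydride attacks C6 anti to the neighbouring C7 methyl, as in the reduction of 2-alkylcyclopentanones to cis-2-alkylcyclopentanols, so the hydroxyl ends cis to that methyl on the face of H7a.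

Step 7
Reactants: 9 methyl (4R,6S,7S,7aS)-6-hydroxy-4,7-dimethyl-1,3,4,6,7,7a-hexahydro-2H-cyclopenta[c]pyridine-2-carboxylate
Product: 10 methyl (4R,4aS,6R,7S,7aR)-6-hydroxy-4,7-dimethyloctahydro-2H-cyclopenta[c]pyridine-2-carboxylate (cis-fused; H4, H4a and H7a on one face)
Conditions: [Ir(cod)(PCy3)(py)]PF6 (5 mol %), H2 (1 atm), CH2Cl2, rt
Reagents that add atoms: none
Why: Hydroxyl-directed homogeneous hydrogenation, in which the cationic iridium centre binds the allylic C6 hydroxyl and delivers H2 to C4a=C5 from the same face, sets H4a cis to H7a and H4 whatever the intrinsic facial bias of the alkene (the descriptors at C6 and C7a change by ranking only).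

Step 8
Reactants: 10 methyl (4R,4aS,6R,7S,7aR)-6-hydroxy-4,7-dimethyloctahydro-2H-cyclopenta[c]pyridine-2-carboxylate
Product: 11 incarvilline, (4R,4aS,6R,7S,7aR)-2,4,7-trimethyloctahydro-1H-cyclopenta[c]pyridin-6-ol
Conditions: LiAlH4 (4 equiv), THF, reflux; H2O/aq NaOH work-up
Reagents that add atoms: none
Why: LiAlH4 reduction of a carbamate to the N-methyl amine passes through the iminium ion, touches no stereocentre and only deprotonates the free alcohol.

Step 9
Reactants: 11 incarvilline
Product: 12 (4R,4aS,6R,7S,7aR)-2,4,7-trimethyloctahydro-1H-cyclopenta[c]pyridin-6-yl 2-methylprop-2-enoate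
Conditions: methacrylic anhydride (1.5 equiv), DMAP (0.2 equiv), Et3N, CH2Cl2, rt
Reagents that add atoms: methacrylic anhydride, C=C(C)C(=O)OC(=O)C(C)=C
Why: DMAP-catalysed acylation with an anhydride esterifies the hindered secondary alcohol with retention at C6, since the C6–O bond is not broken.

Step 10
Reactants: 12 (4R,4aS,6R,7S,7aR)-2,4,7-trimethyloctahydro-1H-cyclopenta[c]pyridin-6-yl 2-methylprop-2-enoate; 13 (S)-citronellol, (3S)-3,7-dimethyloct-6-en-1-ol
Product: 16 (4R,4aS,6R,7S,7aR)-2,4,7-trimethyloctahydro-1H-cyclopenta[c]pyridin-6-yl (2E,6S)-8-hydroxy-2,6-dimethyloct-2-enoate, via methacrylate tosylate salt 14 (not isolated), via target tosylate salt 15 (not isolated)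
Conditions: TsOH (1.0 equiv), 1,2-dichloroethane, rt; 13 (5 equiv), second-generation Hoveyda–Grubbs catalyst (10 mol %), 80 °C, argon sparge; aq NaHCO3 work-up
Reagents that add atoms: none
Why: Olefin cross-metathesis of a methacrylate with a prenyl-type trisubstituted alkene, a pairing known for citronellol and simple methacrylates, should give the conjugated trisubstituted ester as the thermodynamically preferred E isomer with loss of isobutene, while protonation masks the tertiary amine from ruthenium, the free primary alcohol is tolerated and the C6′ stereocentre comes unchanged from 13.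

Compound list
1 | (R)-3-bromo-2-methylpropan-1-ol | C[C@H](CO)CBr | starting material
2 | (E)-but-2-en-1-amine | C/C=C/CN | starting material
3 | (2S)-3-[(2E)-but-2-en-1-ylamino]-2-methylpropan-1-ol | C/C=C/CNC[C@@H](CO)C | intermediate
4 | methyl N-[(2E)-but-2-en-1-yl]-N-[(2S)-3-hydroxy-2-methylpropyl]carbamate | C/C=C/CN(C(=O)OC)C[C@@H](CO)C | intermediate
5 | methyl N-[(2E)-but-2-en-1-yl]-N-[(2S)-2-methyl-3-oxopropyl]carbamate | C/C=C/CN(C(=O)OC)C[C@@H](C=O)C | intermediate
6 | methyl N-[(2E)-but-2-en-1-yl]-N-[(2R)-2-methylbut-3-yn-1-yl]carbamate | C/C=C/CN(C(=O)OC)C[C@@H](C#C)C | intermediate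
7 | Co2(CO)6 complex of the alkyne of 6 | C/C=C/CN(C(=O)OC)C[C@H](C)C12[CH]3[Co]1(=C=O)(=C=O)(=C=O)[Co]23(=C=O)(=C=O)=C=O | intermediate
8 | methyl (4R,7S,7aS)-4,7-dimethyl-6-oxo-1,3,4,6,7,7a-hexahydro-2H-cyclopenta[c]pyridine-2-carboxylate | O=C1C=C2[C@@H](CN(C(=O)OC)C[C@@H]2C)[C@@H]1C | intermediate
9 | methyl (4R,6S,7S,7aS)-6-hydroxy-4,7-dimethyl-1,3,4,6,7,7a-hexahydro-2H-cyclopenta[c]pyridine-2-carboxylate | O[C@@H]1C=C2[C@@H](CN(C(=O)OC)C[C@@H]2C)[C@@H]1C | intermediate
10 | methyl (4R,4aS,6R,7S,7aR)-6-hydroxy-4,7-dimethyloctahydro-2H-cyclopenta[c]pyridine-2-carboxylate | O[C@@H]1C[C@@H]2[C@@H](CN(C(=O)OC)C[C@@H]2C)[C@@H]1C | intermediate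
11 | incarvilline, (4R,4aS,6R,7S,7aR)-2,4,7-trimethyloctahydro-1H-cyclopenta[c]pyridin-6-ol | O[C@@H]1C[C@@H]2[C@@H](CN(C)C[C@@H]2C)[C@@H]1C | intermediate
12 | (4R,4aS,6R,7S,7aR)-2,4,7-trimethyloctahydro-1H-cyclopenta[c]pyridin-6-yl 2-methylprop-2-enoate | C=C(C)C(=O)O[C@@H]1C[C@@H]2[C@@H](CN(C)C[C@@H]2C)[C@@H]1C | intermediate
13 | (S)-citronellol, (3S)-3,7-dimethyloct-6-en-1-ol | CC(C)=CCC[C@H](C)CCO | starting material
14 | 4-methylbenzenesulfonate salt of 12 | C=C(C)C(=O)O[C@@H]1C[C@@H]2[C@@H](C[NH+](C)C[C@@H]2C)[C@@H]1C.Cc1ccc(cc1)S(=O)(=O)[O-] | intermediate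
15 | 4-methylbenzenesulfonate salt of 16 | C/C(=C\CC[C@H](C)CCO)C(=O)O[C@@H]1C[C@@H]2[C@@H](C[NH+](C)C[C@@H]2C)[C@@H]1C.Cc1ccc(cc1)S(=O)(=O)[O-] | intermediate
16 | (4R,4aS,6R,7S,7aR)-2,4,7-trimethyloctahydro-1H-cyclopenta[c]pyridin-6-yl (2E,6S)-8-hydroxy-2,6-dimethyloct-2-enoate | C/C(=C\CC[C@H](C)CCO)C(=O)O[C@@H]1C[C@@H]2[C@@H](CN(C)C[C@@H]2C)[C@@H]1C | target

Total step count: 10. Longest linear sequence: 10 steps (1 to 16).

Steps most likely to fail

Step 5. The insertion of the 1,2-disubstituted crotyl alkene into the cobalt–carbon bond may be too slow, so that decomplexation and alkyne oligomerisation win. The chair preference of the tether may also be too weak at 83 °C for useful facial selectivity. The fallback takes the C7 methyl group out of the cycloaddition and adds it afterwards by enolate alkylation. It sets out from 1. Prop-2-en-1-amine takes the place of 2 in the operations of steps 1 to 4. This should give (2S)-2-methyl-3-(prop-2-en-1-ylamino)propan-1-ol F1, its N-methoxycarbonyl derivative F2, the corresponding aldehyde F3 and the N-allyl enyne F4. The monosubstituted alkene of F4 inserts much more readily. The dicobalt hexacarbonyl complex F5, opened at room temperature with N-methylmorpholine N-oxide, should therefore collapse to the C7-unsubstituted enone F6 under milder and more selective conditions. Kinetic deprotonation at C7 (LDA, THF, −78 °C) gives the cross-conjugated lithium dienolate F7, and MeI alkylates it anti to the C7a–C1 bond. The product is 8, where the route is rejoined.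

Step 10. Both alkenes are hindered and the methacrylate is the limiting partner, so the ruthenium carbene may decay before productive turnover. Incomplete masking of the amine would speed this decay. The fallback replaces metathesis by a Horner–Wadsworth–Emmons olefination and sets out from 11 and 13. Alcohol 11 is esterified with 2-(diethoxyphosphoryl)propanoic acid (EDC·HCl, DMAP, CH2Cl2) to the incarvillinyl 2-(diethoxyphosphoryl)propanoate F8. Citronellol 13 is cleaved by ozonolysis (O3, CH2Cl2/MeOH, −78 °C; Me2S) to (4S)-6-hydroxy-4-methylhexanal F9. The two are joined with LiCl and DBU in MeCN, conditions that tolerate the amine and the free alcohol and favour the E-enoate. The product is 16.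

Step 6. Facial selectivity of hydride delivery may be poor, because the piperidine ring shields the face that the C7 methyl leaves open. An error here is passed on by the directed hydrogenation of step 7. The fallback reverses the order of the reductions and corrects C6 by an invertive esterification. It sets out from 8. Hydrogenation over Pd/C (EtOAc, 1 atm H2) from the face of H7a, away from the body of the piperidine ring, should give the cis-fused ketone F10. LiAlH4 (THF, reflux) reduces the carbamate and, attacking the convex face, the ketone. This should give 6-epi-incarvilline F11 with the hydroxyl trans to the C7 methyl. A Mitsunobu reaction with methacrylic acid (PPh3, DIAD, toluene, 0 °C to rt) inverts C6 and comes back to the route at 12.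

Further compounds
F1 | step 5 | (2S)-2-methyl-3-(prop-2-en-1-ylamino)propan-1-ol | C=CCNC[C@@H](CO)C
F2 | step 5 | methyl N-[(2S)-3-hydroxy-2-methylpropyl]-N-(prop-2-en-1-yl)carbamate | C=CCN(C(=O)OC)C[C@@H](CO)C
F3 | step 5 | methyl N-[(2S)-2-methyl-3-oxopropyl]-N-(prop-2-en-1-yl)carbamate | C=CCN(C(=O)OC)C[C@@H](C=O)C
F4 | step 5 | methyl N-[(2R)-2-methylbut-3-yn-1-yl]-N-(prop-2-en-1-yl)carbamate | C=CCN(C(=O)OC)C[C@@H](C#C)C
F5 | step 5 | Co2(CO)6 complex of the alkyne of F4 | C=CCN(C(=O)OC)C[C@H](C)C12[CH]3[Co]1(=C=O)(=C=O)(=C=O)[Co]23(=C=O)(=C=O)=C=O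
F6 | step 5 | methyl (4R,7aS)-4-methyl-6-oxo-1,3,4,6,7,7a-hexahydro-2H-cyclopenta[c]pyridine-2-carboxylate | O=C1C=C2[C@@H](CN(C(=O)OC)C[C@@H]2C)C1
F7 | step 5 | lithium C6,C7-dienolate of F6 | [Li+].[O-]C1=C[C@@H]2CN(C(=O)OC)C[C@H](C)C2=C1
F8 | step 10 | (4R,4aS,6R,7S,7aR)-2,4,7-trimethyloctahydro-1H-cyclopenta[c]pyridin-6-yl 2-(diethoxyphosphoryl)propanoate (both epimers at the phosphonate carbon) | CCOP(=O)(OCC)C(C)C(=O)O[C@@H]1C[C@@H]2[C@@H](CN(C)C[C@@H]2C)[C@@H]1C
F9 | step 10 | (4S)-6-hydroxy-4-methylhexanal | O=CCC[C@H](C)CCO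
F10 | step 6 | methyl (4R,4aS,7S,7aR)-4,7-dimethyl-6-oxooctahydro-2H-cyclopenta[c]pyridine-2-carboxylate | O=C1C[C@@H]2[C@@H](CN(C(=O)OC)C[C@@H]2C)[C@@H]1C
F11 | step 6 | 6-epi-incarvilline, (4R,4aS,6S,7S,7aR)-2,4,7-trimethyloctahydro-1H-cyclopenta[c]pyridin-6-ol | O[C@H]1C[C@@H]2[C@@H](CN(C)C[C@@H]2C)[C@@H]1C
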